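**Strategy.** Everything rests on cutting ring B of the decalin at two bonds, the ring A/ring B fusion bond C5–C10 and C8–C9. Ring B, with C11 on C9 and four contiguous stereocentres (C5, C8, C9, C10), is the retron of an endo intramolecular Diels–Alder reaction of an acyclic (E,E,E)-trienimide: the C11 carbonyl, carrying an oxazolidinone auxiliary, activates the C9=C10 dienophile, C5=C6–C7=C8 is the diene and C1–C4 the tether. One operation closes both rings and sets all four ring stereocentres. C13 arrives with a Wittig fragment from a chiral lactone; the C8 oxygen is installed late by strain-accelerated tertiary C–H hydroxylation with retention, then formylated.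

Key step: step 7

Remark: labdane numbering is used for all intermediates (decalin C1–C10, side chain C11–C16, C17 on C8, C18/C19 on C4, C20 on C10; α is the face opposite C20), and 2,2-dimethylpent-4-enal, (E)-prop-1-en-1-ylboronic acid and (R)-4-methyldihydrofuran-2(3H)-one are taken as commercial.

Step 1
Reactants: 1 2,2-dimethylpent-4-enal
Product: 2 (E)-1-iodo-3,3-dimethylhexa-1,5-diene
Conditions: CHI3, CrCl2, THF/dioxane, 0 °C → rt
Reagents that add atoms: iodoform, IC(I)I
Why: Takai olefination of the non-enolisable aldehyde, in which the gem-dichromium species from CHI3 and CrCl2 adds to C=O and eliminates to the (E)-vinyl iodide (future C5=C6) while the terminal alkene is untouched.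

Step 2
Reactants: 2 (E)-1-iodo-3,3-dimethylhexa-1,5-diene; 3 (E)-prop-1-en-1-ylboronic acid
Product: 4 (2E,4E)-6,6-dimethylnona-2,4,8-triene
Conditions: Pd(PPh3)4 (5 mol %), 2 M aq. NaOH, THF, 50 °C
Reagents that add atoms: none
Why: Suzuki–Miyaura coupling of an alkenyl iodide with an alkenylboronic acid goes with retention at both partners, so the (E,E)-diene C5=C6–C7=C8–C17 is fixed by the two (E)-building blocks.

Step 3
Reactants: 5 methyl acetoacetate
Product: 6 methyl (E)-3-{[(trifluoromethyl)sulfonyl]oxy}but-2-enoate
Conditions: Tf2O, 25% aq. Me4NOH, hexanes, 5 °C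
Reagents that add atoms: trifluoromethanesulfonic anhydride, O=S(=O)(OS(=O)(=O)C(F)(F)F)C(F)(F)F
Why: Stereoselective enol triflation of the β-keto ester, in which the non-coordinating tetramethylammonium counter-ion leaves the enolate unchelated so that the (E)-enol triflate (OTf trans to CO2Me) should form.

Step 4
Reactants: 4 (2E,4E)-6,6-dimethylnona-2,4,8-triene; 6 methyl (E)-3-{[(trifluoromethyl)sulfonyl]oxy}but-2-enoate
Product: 8 methyl (2E,8E,10E)-3,7,7-trimethyldodeca-2,8,10-trienoate, via B-alkyl-9-BBN adduct 7 (not isolated)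
Conditions: 9-BBN (1.05 equiv), THF, 0 °C → rt; then 6, Pd(dppf)Cl2 (5 mol %), AsPh3, 3 M aq. K3PO4, DMF, rt
Reagents that add atoms: none
Why: 9-BBN hydroborates the monosubstituted alkene anti-Markovnikov far faster than the hindered conjugated diene, and the B-alkyl Suzuki–Miyaura coupling with the electron-poor enol triflate goes with retention, giving the (2E)-enoate with the tether trans to the ester and the future C20 methyl cis to C11.

Step 5
Reactants: 8 methyl (2E,8E,10E)-3,7,7-trimethyldodeca-2,8,10-trienoate
Product: 9 (2E,8E,10E)-3,7,7-trimethyldodeca-2,8,10-trienoic acid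
Conditions: LiOH·H2O, THF/MeOH/H2O, 50 °C; then 1 M HCl
Reagents that add atoms: lithium hydroxide, [Li+].[OH-]
Why: Ester saponification, in which the conjugated carboxylate formed should neither deconjugate nor lose its (2E) geometry.

Step 6
Reactants: 9 (2E,8E,10E)-3,7,7-trimethyldodeca-2,8,10-trienoic acid; 10 (S)-4-benzyloxazolidin-2-one
Product: 12 (S)-4-benzyl-3-[(2E,8E,10E)-3,7,7-trimethyldodeca-2,8,10-trienoyl]oxazolidin-2-one, via mixed pivalic anhydride 11 (not isolated)
Conditions: PivCl, Et3N, THF, −20 °C; then 10, LiCl, −20 °C → rt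
Reagents that add atoms: none
Why: N-acylation of the oxazolidinone through the mixed pivalic anhydride, which is attacked at the less hindered enoyl carbonyl under conditions too mild to touch the γ-protons.

Step 7
Reactants: 12 (S)-4-benzyl-3-[(2E,8E,10E)-3,7,7-trimethyldodeca-2,8,10-trienoyl]oxazolidin-2-one
Product: 13 (S)-4-benzyl-3-[(1S,2S,4aS,8aS)-2,5,5,8a-tetramethyl-1,2,4a,5,6,7,8,8a-octahydronaphthalene-1-carbonyl]oxazolidin-2-one (trans-fused; Δ6, 5α-H, 8α-H with C17 β, 9α-H, C20 β)
Conditions: Me2AlCl (1.6 equiv), CH2Cl2, −30 °C → 0 °C; then 1 M HCl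
Reagents that add atoms: none
Why: Two-point binding of both imide carbonyls to a dimethylaluminium cation (from excess Me2AlCl) locks the s-cis enoyl unit and lowers its LUMO, and the tethered diene then adds in a concerted, asynchronous [4+2] cycloaddition that forms C5–C10 and C8–C9; the closest known reaction type is the Lewis acid-promoted intramolecular Diels–Alder reaction of (E,E,E)-trienimides bearing oxazolidinone auxiliaries. Ring B closes as the cyclohexene of the suprafacial [4π+2π] addition, and ring A closes at the same moment as the six-membered carbocycle spanned by the four-carbon tether C1–C4 when C5–C10 forms, the tether lying anti (exo) in the endo transition state, which makes the fusion trans. The absolute configuration at C9 and C10 is set by the auxiliary, whose benzyl group shields the C9 Re face of the chelate so that the diene adds to the Si face, and the cis relation of C20 and C11 follows from the (2E) dienophile geometry. C5 (5α-H) and C8 (8α-H, C17 β) follow from the endo rule and the (E,E) diene geometry, the outside substituents C4 and C17 ending up cis to the endo C11 carbonyl. The step needs endo over exo closure despite the 1,3-diaxial C19/C20 methyl contact that develops in the trans-fused transition state, which the chelated, strongly endo-directing carbonyl should secure, and it needs enough reactivity for a β,β-disubstituted dienophile, which the cationic chelate, the electron-rich 1-methyl diene, intramolecularity and the Thorpe–Ingold effect of the C4 gem-dimethyl group should supply.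

Step 8
Reactants: 13 the Diels–Alder adduct
Product: 14 [(1S,2S,4aS,8aS)-2,5,5,8a-tetramethyl-1,2,4a,5,6,7,8,8a-octahydronaphthalen-1-yl]methanol
Conditions: LiBH4, MeOH (1 equiv), Et2O, 0 °C
Reagents that add atoms: none
Why: Reductive cleavage of the N-acyloxazolidinone, in which borohydride attacks the exocyclic carbonyl and reduces it through to the C11 alcohol, releasing auxiliary 10 and touching no stereocentre.

Step 9
Reactants: 14 the C11 alcohol
Product: 15 (1S,2S,4aS,8aS)-2,5,5,8a-tetramethyl-1,2,4a,5,6,7,8,8a-octahydronaphthalene-1-carbaldehyde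
Conditions: Dess–Martin periodinane, NaHCO3, CH2Cl2, 0 °C → rt
Reagents that add atoms: none
Why: Dess–Martin oxidation under buffered, non-basic conditions should give the C11 aldehyde without epimerising C9.

Step 10
Reactants: 16 (R)-4-methyldihydrofuran-2(3H)-one
Product: 17 (R)-(3-carboxy-2-methylpropyl)triphenylphosphonium bromide
Conditions: PPh3·HBr, neat, 150 °C
Reagents that add atoms: triphenylphosphine hydrobromide, Br.P(c1ccccc1)(c1ccccc1)c1ccccc1
Why: Phosphonium salt formation by SN2 opening of the protonated lactone at its O–CH2 carbon by triphenylphosphine, which leaves the stereocentre (future C13) untouched.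

Step 11
Reactants: 15 the C11 aldehyde; 17 (R)-(3-carboxy-2-methylpropyl)triphenylphosphonium bromide
Product: 19 (11Z,13R)-8αH-labda-6,11-dien-15-oic acid, via carboxylate ylide 18 (not isolated)
Conditions: 17 (1.5 equiv), KN(SiMe3)2 (3.0 equiv), THF, 0 °C; then 15, −78 °C → rt; then 1 M HCl
Reagents that add atoms: none
Why: Wittig reaction of the non-stabilised carboxylate ylide with the hindered aldehyde forms C11=C12 (mainly Z, which is irrelevant because the alkene is hydrogenated next), and addition at low temperature should outrun enolisation at C9.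

Step 12
Reactants: 19 the dienoic acid
Product: 20 (13S)-8αH-labdan-15-oic acid (C17 β)
Conditions: H2 (3 atm), 10% Pd/C, EtOAc, rt
Reagents that add atoms: none
Why: Heterogeneous catalytic hydrogenation saturates the two disubstituted alkenes (C6=C7 and C11=C12) and creates no stereocentre.

Step 13
Reactants: 20 (13S)-8αH-labdan-15-oic acid
Product: 21 (5S,8R,9R,10S,13S)-8-hydroxylabdan-15-oic acid (labdanolic acid, 8α-OH)
Conditions: methyl(trifluoromethyl)dioxirane (1.5 equiv), CH2Cl2/1,1,1-trifluoroacetone, −20 °C → 0 °C
Reagents that add atoms: methyl(trifluoromethyl)dioxirane, CC1(OO1)C(F)(F)F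
Why: Dioxirane C–H hydroxylation by concerted oxygen insertion with retention, expected at the equatorial tertiary C8–H because its transition state relieves the 1,3-diaxial C17/C20 methyl strain, whereas C5–H and C9–H are axial and shielded and C13–H is deactivated by the β-carboxyl group, so that 8α-H becomes 8α-OH.

Step 14
Reactants: 21 labdanolic acid
Product: 22 (5S,8R,9R,10S,13S)-8-(formyloxy)labdan-15-oic acid (target)
Conditions: acetic formic anhydride (5 equiv), pyridine, 0 °C → rt; then THF/H2O, rt
Reagents that add atoms: acetic formic anhydride, CC(=O)OC=O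
Why: O-formylation of the tertiary alcohol by the more electrophilic formyl carbonyl of the mixed anhydride, after which the mixed anhydride formed at the carboxyl group is hydrolysed in the aqueous step, which the tertiary formate should survive.

**Compound list**

1 | 2,2-dimethylpent-4-enal | C=CCC(C)(C)C=O | starting material
2 | (E)-1-iodo-3,3-dimethylhexa-1,5-diene | I/C=C/C(C)(C)CC=C | intermediate
3 | (E)-prop-1-en-1-ylboronic acid | C/C=C/B(O)O | starting material
4 | (2E,4E)-6,6-dimethylnona-2,4,8-triene | C/C=C/C=C/C(C)(C)CC=C | intermediate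
5 | methyl acetoacetate | CC(=O)CC(=O)OC | starting material
6 | methyl (E)-3-{[(trifluoromethyl)sulfonyl]oxy}but-2-enoate | COC(=O)/C=C(\C)OS(=O)(=O)C(F)(F)F | intermediate
7 | 9-[(5E,7E)-4,4-dimethylnona-5,7-dien-1-yl]-9-borabicyclo[3.3.1]nonane | C/C=C/C=C/C(C)(C)CCCB1C2CCCC1CCC2 | intermediate (not isolated)
8 | methyl (2E,8E,10E)-3,7,7-trimethyldodeca-2,8,10-trienoate | COC(=O)/C=C(\C)CCCC(C)(C)/C=C/C=C/C | intermediate
9 | (2E,8E,10E)-3,7,7-trimethyldodeca-2,8,10-trienoic acid | OC(=O)/C=C(\C)CCCC(C)(C)/C=C/C=C/C | intermediate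
10 | (S)-4-benzyloxazolidin-2-one | O=C1N[C@@H](Cc2ccccc2)CO1 | starting material
11 | mixed anhydride of acid 9 with pivalic acid | CC(C)(C)C(=O)OC(=O)/C=C(\C)CCCC(C)(C)/C=C/C=C/C | intermediate (not isolated)
12 | (S)-4-benzyl-3-[(2E,8E,10E)-3,7,7-trimethyldodeca-2,8,10-trienoyl]oxazolidin-2-one | O=C1OC[C@H](Cc2ccccc2)N1C(=O)/C=C(\C)CCCC(C)(C)/C=C/C=C/C | intermediate
13 | (S)-4-benzyl-3-[(1S,2S,4aS,8aS)-2,5,5,8a-tetramethyl-1,2,4a,5,6,7,8,8a-octahydronaphthalene-1-carbonyl]oxazolidin-2-one (Δ6, 5α-H, 8α-H, 9α-H, C17 and C20 β) | O=C1OC[C@H](Cc2ccccc2)N1C(=O)[C@@H]3[C@@]4(C)CCCC(C)(C)[C@@H]4C=C[C@@H]3C | intermediate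
14 | [(1S,2S,4aS,8aS)-2,5,5,8a-tetramethyl-1,2,4a,5,6,7,8,8a-octahydronaphthalen-1-yl]methanol | OC[C@@H]1[C@@]2(C)CCCC(C)(C)[C@@H]2C=C[C@@H]1C | intermediate
15 | (1S,2S,4aS,8aS)-2,5,5,8a-tetramethyl-1,2,4a,5,6,7,8,8a-octahydronaphthalene-1-carbaldehyde | O=C[C@@H]1[C@@]2(C)CCCC(C)(C)[C@@H]2C=C[C@@H]1C | intermediate
16 | (R)-4-methyldihydrofuran-2(3H)-one | C[C@H]1COC(=O)C1 | starting material
17 | (R)-(3-carboxy-2-methylpropyl)triphenylphosphonium bromide | C[C@@H](C[P+](c1ccccc1)(c1ccccc1)c1ccccc1)CC(=O)O.[Br-] | intermediate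
18 | potassium (R)-3-methyl-4-(triphenylphosphoranylidene)butanoate | C[C@@H](C=P(c1ccccc1)(c1ccccc1)c1ccccc1)CC(=O)[O-].[K+] | intermediate (not isolated)
19 | (11Z,13R)-8αH-labda-6,11-dien-15-oic acid (5α-H, 9α-H, C17 and C20 β) | C[C@@H](/C=C\[C@@H]1[C@@]2(C)CCCC(C)(C)[C@@H]2C=C[C@@H]1C)CC(=O)O | intermediate
20 | (13S)-8αH-labdan-15-oic acid (C17 β) | C[C@@H](CC[C@@H]1[C@@]2(C)CCCC(C)(C)[C@@H]2CC[C@@H]1C)CC(=O)O | intermediate
21 | (5S,8R,9R,10S,13S)-8-hydroxylabdan-15-oic acid (labdanolic acid) | C[C@@H](CC[C@@H]1[C@@]2(C)CCCC(C)(C)[C@@H]2CC[C@@]1(C)O)CC(=O)O | intermediate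
22 | (5S,8R,9R,10S,13S)-8-(formyloxy)labdan-15-oic acid | C[C@@H](CC[C@@H]1[C@@]2(C)CCCC(C)(C)[C@@H]2CC[C@@]1(C)OC=O)CC(=O)O | target

**Step count.** Total: 14 steps. Longest linear sequence: 12 steps (steps 1, 2, 4, 5, 6, 7, 8, 9, 11, 12, 13, 14).

**Steps most likely to fail**

Step 7. Formation of the congested C5–C10 bond to a β,β-disubstituted dienophile may be slower than Lewis-acid-induced oligomerisation of the diene, and at the higher temperature then needed exo (cis-fused) closure and attack on the shielded face may compete. The fallback replaces chelate control by iminium catalysis and sets out from ester 8. DIBAL-H reduction (CH2Cl2, −78 °C) should give (2E,8E,10E)-3,7,7-trimethyldodeca-2,8,10-trien-1-ol F1, and MnO2 oxidation (CH2Cl2, rt) should give (2E,8E,10E)-3,7,7-trimethyldodeca-2,8,10-trienal F2. Intramolecular Diels–Alder reaction of F2 is then catalysed by the enantiomer of the 5-benzyl-2-tert-butyl-3-methylimidazolidin-4-one salt whose benzyl group shields the C9 Re face of the iminium ion (acid co-catalyst, MeCN/H2O, −20 °C). It should deliver aldehyde 15 directly, so the fallback comes back to the route at 15.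

Step 13. Oxygen insertion may occur at other C–H bonds (ring methylenes at C2 and C3, or C13–H) or the material may be over-oxidised, so that the C8 alcohol is not obtained cleanly. The fallback brings the oxygen in through alkene chemistry and sets out from alcohol 14. Alkene migration with RhCl3·3H2O (cat., EtOH, reflux) should give the trisubstituted isomer drim-7-en-11-ol F3. Epoxidation with mCPBA from the α face, opposite C20, should give 7α,8α-epoxydriman-11-ol F4, and LiAlH4 opening at C7 (THF, reflux) should give driman-8α,11-diol F5. Oxidation of the primary alcohol (TEMPO, PhI(OAc)2, CH2Cl2) should give 8α-hydroxydriman-11-al F6. Wittig reaction with ylide 18, using one further equivalent of KN(SiMe3)2 for the hydroxyl group, should give (11Z,13R)-8α-hydroxylabd-11-en-15-oic acid F7. Hydrogenation (H2, Pd/C) then gives labdanolic acid 21, where the fallback comes back to the route.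

Step 8. With so hindered an acyl group, hydride may attack the endocyclic carbamate carbonyl, opening the auxiliary ring instead of releasing the acyl group. The fallback separates cleavage from reduction and sets out from adduct 13. Hydrolysis with lithium hydroperoxide (LiOH, H2O2, THF/H2O, 0 °C), which is selective for the exocyclic carbonyl, should give (1S,2S,4aS,8aS)-2,5,5,8a-tetramethyl-1,2,4a,5,6,7,8,8a-octahydronaphthalene-1-carboxylic acid F8. Reduction with LiAlH4 (THF, 0 °C → rt) then gives alcohol 14, where the fallback comes back to the route.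

**Further compounds**

F1 | step 7 | (2E,8E,10E)-3,7,7-trimethyldodeca-2,8,10-trien-1-ol | OC/C=C(\C)CCCC(C)(C)/C=C/C=C/C
F2 | step 7 | (2E,8E,10E)-3,7,7-trimethyldodeca-2,8,10-trienal | O=C/C=C(\C)CCCC(C)(C)/C=C/C=C/C
F3 | step 13 | drim-7-en-11-ol | OC[C@@H]1[C@@]2(C)CCCC(C)(C)[C@@H]2CC=C1C
F4 | step 13 | 7α,8α-epoxydriman-11-ol | OC[C@@H]1[C@@]2(C)CCCC(C)(C)[C@@H]2C[C@H]3O[C@@]13C
F5 | step 13 | driman-8α,11-diol | OC[C@@H]1[C@@]2(C)CCCC(C)(C)[C@@H]2CC[C@@]1(C)O
F6 | step 13 | 8α-hydroxydriman-11-al | O=C[C@@H]1[C@@]2(C)CCCC(C)(C)[C@@H]2CC[C@@]1(C)O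
F7 | step 13 | (11Z,13R)-8α-hydroxylabd-11-en-15-oic acid | C[C@@H](/C=C\[C@@H]1[C@@]2(C)CCCC(C)(C)[C@@H]2CC[C@@]1(C)O)CC(=O)O
F8 | step 8 | (1S,2S,4aS,8aS)-2,5,5,8a-tetramethyl-1,2,4a,5,6,7,8,8a-octahydronaphthalene-1-carboxylic acid | OC(=O)[C@@H]1[C@@]2(C)CCCC(C)(C)[C@@H]2C=C[C@@H]1C
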